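## Analysis of the target

Target 21 is a flavonol: a 4H-chromen-4-one (rings A and C) with a 4-(3-methylbut-2-enyloxy)phenyl group (ring B) at C2 and a hydroxyl at C3. It has no stereocentre and no stereogenic double bond, so the task is one of regiochemistry and functional-group tolerance. Ring A carries three adjacent oxygens, hydroxyl at C5, methoxyl at C6 and hydroxyl at C7, and the alkylated oxygen is the middle one, the pattern that selective methylation or demethylation of a 5,6,7-trioxygenated flavone delivers least reliably. The aryl prenyl ether rules out hydrogenolysis, strong Brønsted or Lewis acids and electrophilic oxidants. The 3-hydroxypyranone is oxidised easily as its anion, and C2 of the chromone is open to conjugate attack. Four oxygens have to end up differentiated (3-OH, 5-OH, 7-OH, 4'-O-prenyl), so the prenyl group cannot be put on late. The route rests on one structural feature: C5 and C7 are ortho and para to C4a, the carbon that bears the C4 carbonyl, while C6 is meta to it. A 5,7-difluoro-6-methoxychromone is therefore electrophilic at exactly the two carbons that must become C–OH, and the methoxyl between them is inert.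

## Retrosynthetic reasoning

**21 back to 20 and 19.** The last two operations only unmask oxygen. The 3-O-methoxymethyl acetal of 20 is cut with dilute acid, and the two 2-(trimethylsilyl)ethyl ethers of 19 are cut with fluoride. These groups were chosen because neither removal needs hydrogen, a strong Lewis acid or an oxidant, so the prenyl ether and the methoxyl survive. The only acid step acts on an enol acetal, which ionises far more readily than an aryl prenyl ether.

**19 back to 15 and 16.** The C7–O and C5–O bonds are cut. They are the only ring A bonds whose carbons are conjugated to the C4 carbonyl, so both hydroxyls trace back to fluorides and the 6-methoxyl needs no differentiation. The forward reaction must substitute twice with alkoxide 17 (made from 16, of which two equivalents are consumed). Each substitution has to leave a neutral ether so that the ring stays electrophilic, and the alkoxide must not add at C2. Monoether 18 is the expected intermediate.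

**15 back to 14 and 12.** The 3-oxygen is capped (15 from 14) so that no oxyanion conjugated to the carbonyl forms under alkoxide. Flavonol 14 is then opened across O1–C2 and C3–O to chalcone 12. An Algar–Flynn–Oyamada oxidation closes ring C and installs the 3-oxygen in one operation, passing through dihydroflavonol 13. The substituent that ends at C5 is a small fluorine, which should not cause the diversion to aurones seen with bulky groups at that position.

**12 back to 8 and 11; 11 back to 9 and 10.** The Cα=Cβ bond of the chalcone (later C3–C2) is cut by a retro-aldol condensation. This makes the route convergent and brings in ring B with the prenyl ether already in place, made from 9 and 10 by a single O-alkylation.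

**8 back to 7, 3 and 4; 3 back to 2 and 1.** The aryl–acyl bond (later C4a–C4) is cut. In 3 the hydrogen to be replaced lies between the acetal oxygen and a fluorine, so lithiation to 5 is regiochemically unambiguous (the two such sites are equivalent by symmetry), and acylation with 4 through adduct 6 gives 7. This avoids a Lewis-acid Fries rearrangement, which would endanger the methoxyl. Acid then frees phenol 8. Phenol 2 comes from boronic acid 1 by exchanging C–B for C–O, so the methoxyl flanked by two fluorines is bought, not made.

## Alternatives that were turned down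

**Alternative 1:** Ring C is disconnected at C3–C4. The precursor is the ether-linked dialdehyde A2, in which a ring A benzaldehyde is joined through O1 to an α-aryl acetaldehyde. A carbene from a triazolium salt would turn the aromatic aldehyde into an acyl-anion equivalent that adds to the aliphatic aldehyde, closing ring C as the trans-dihydroflavonol A1.
- In its favour: C3 and C4 arrive at the right oxidation levels in one catalytic, redox-neutral step.
- Against it: the aromatic aldehyde of A2 sits between two ortho oxygens and is the slower one to form the acyl anion, so the regioisomeric ketol is a real risk. The α-aryloxy-α-aryl aldehyde is highly enolisable and fragile. A1 still needs oxidation to the flavonol, and two stereocentres are made only to be erased.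
- Decisive point: ring A of A2 must already hold two protected hydroxyls around a methoxyl, so the central difficulty is only moved into the starting material. The chosen route buys that pattern in 1 and proves it in one substitution step.
- Where it is stronger: it avoids any alkoxide step on a chromone.

**Alternative 2:** Ring B is disconnected at C1'–C2' and C5'–C6'. The 2-ethynylchromone A4 would undergo a Diels–Alder reaction with trans-1-methoxy-3-(trimethylsilyloxy)buta-1,3-diene A5, and loss of the methoxy and silyl groups would aromatise the adduct to the 4'-phenol A3.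
- In its favour: the 4'-oxygen appears free and alone, so prenylation is unambiguous and other 4'-ethers would be easy to make. On that point it is stronger than the chosen route, which fixes the ether at the outset.
- Against it: ring B is a para-substituted benzene that 4-hydroxybenzaldehyde 9 supplies directly. A4 is an ynenone at which the diene can also add in a conjugate sense. A4 needs the same differentiated ring A as Alternative 1. The end game must cleave three acetals, two of them aryl acetals, with acid in the presence of the prenyl ether.
- In the chosen route acid meets only one labile enol acetal, and the pericyclic step is replaced by a convergent aldol condensation.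

**Alternative 3:** Ring A is disconnected at C4a–C5. A pyranone derived from kojic acid A8 carries the tert-butyl β-keto ester side chain in A7. Thermolysis of the ester would unmask an acylketene whose dienol closes by six-electron electrocyclisation onto the pyranone, and tautomerisation gives A6, which is the same compound as 20.
- In its favour: the three ring A oxygens are differentiated by construction, no protecting group is needed on ring A, and only one deprotection remains. On oxygen differentiation it is as strong as the chosen route, and it is shorter after the key step.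
- Against it: A7 requires arylation of the pyranone, homologation of the hydroxymethyl carbon and a crossed Claisen acylation. The electrocyclisation has to overcome the loss of pyranone conjugation at a temperature where acylketenes also dimerise or are trapped. The uncertainty is therefore spread over the precursor and the key step.
- The chosen route reaches its precursor 15 by textbook reactions and concentrates the risk in one well-understood two-electron step.

Key step: step 9

Remark: 13 is formed as a racemate and its two stereocentres are erased in the same flask. Monoether 18 is drawn as the 7-ether; if the C5 fluoride left first, the regioisomeric monoether would converge on the same 19. Step 9 consumes two equivalents of alcohol 16, one for each new ether.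

## Route

Step 1
Reactants: 1 3,5-difluoro-4-methoxyphenylboronic acid
Product: 2 3,5-difluoro-4-methoxyphenol
Conditions: 30% aq H2O2, THF, 0 °C to rt
Reagents that add atoms: hydrogen peroxide, OO
Why: Ipso-hydroxylation of an arylboronic acid: hydroperoxide adds to boron, the aryl group migrates from boron to oxygen and the borate ester hydrolyses, so the phenol oxygen appears exactly where boron was.

Step 2
Reactants: 2 3,5-difluoro-4-methoxyphenol
Product: 3 1,3-difluoro-2-methoxy-5-(methoxymethoxy)benzene
Conditions: MOMCl, i-Pr2NEt, CH2Cl2, 0 °C to rt
Reagents that add atoms: chloromethyl methyl ether, COCCl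
Why: O-alkylation of an acidic phenol with an α-chloro ether (Williamson-type acetal formation); the acetal is needed as a directing group for the next step.

Step 3
Reactants: 3 1,3-difluoro-2-methoxy-5-(methoxymethoxy)benzene; 4 N-methoxy-N-methylacetamide
Product: 7 1-[2,4-difluoro-3-methoxy-6-(methoxymethoxy)phenyl]ethan-1-one, via aryllithium 5 (not isolated), via lithium hemiaminal adduct 6 (not isolated)
Conditions: n-BuLi, THF, −78 °C; then 4, −78 to −40 °C; aq NH4Cl
Reagents that add atoms: none
Why: Directed ortho-metalation at the hydrogen flanked by the acetal oxygen and a fluorine (cooperative directing groups; both such sites are equivalent), followed by a Weinreb ketone synthesis in which the chelated adduct 6 prevents over-addition. Holding −78 °C keeps the ortho-fluoro aryllithium from losing LiF.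

Step 4
Reactants: 7 1-[2,4-difluoro-3-methoxy-6-(methoxymethoxy)phenyl]ethan-1-one
Product: 8 1-(2,4-difluoro-6-hydroxy-3-methoxyphenyl)ethan-1-one
Conditions: HCl (1.25 M in MeOH), rt to 40 °C
Reagents that add atoms: none
Why: Acid-catalysed transacetalisation of an aryl methoxymethyl ether, made easier by the ortho carbonyl; the aryl methyl ether and the C–F bonds are inert to dilute acid.

Step 5
Reactants: 9 4-hydroxybenzaldehyde; 10 prenyl bromide (1-bromo-3-methylbut-2-ene)
Product: 11 4-(3-methylbut-2-enyloxy)benzaldehyde
Conditions: K2CO3, DMF, rt to 50 °C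
Reagents that add atoms: none
Why: Williamson ether synthesis; the phenoxide attacks the primary allylic bromide in an SN2 sense at oxygen, and the para-formyl group suppresses C-alkylation.

Step 6
Reactants: 8 1-(2,4-difluoro-6-hydroxy-3-methoxyphenyl)ethan-1-one; 11 4-(3-methylbut-2-enyloxy)benzaldehyde
Product: 12 (E)-1-(2,4-difluoro-6-hydroxy-3-methoxyphenyl)-3-[4-(3-methylbut-2-enyloxy)phenyl]prop-2-en-1-one
Conditions: KOH (aq), EtOH, 0 °C to rt; then dil. HCl, 0 °C
Reagents that add atoms: none
Why: Claisen–Schmidt condensation; E1cB dehydration gives the conjugated E-alkene. Under the basic conditions ring A is a phenoxide, which should protect the activated fluorides from substitution by hydroxide or ethoxide.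

Step 7
Reactants: 12 (E)-1-(2,4-difluoro-6-hydroxy-3-methoxyphenyl)-3-[4-(3-methylbut-2-enyloxy)phenyl]prop-2-en-1-one
Product: 14 5,7-difluoro-3-hydroxy-6-methoxy-2-[4-(3-methylbut-2-enyloxy)phenyl]-4H-chromen-4-one, via trans-dihydroflavonol 13 (not isolated)
Conditions: 30% aq H2O2, aq NaOH, MeOH, 0 °C to rt; then dil. HCl, 0 °C
Reagents that add atoms: hydrogen peroxide, OO
Why: Algar–Flynn–Oyamada oxidation: the phenoxide closes onto Cβ (6-endo) while Cα is hydroxylated by hydroperoxide, and 13 is dehydrogenated in the same medium. The fluorine next to the carbonyl is small enough not to twist the enone towards aurone formation, and the electron-rich prenyl alkene does not react with the nucleophilic oxidant.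

Step 8
Reactants: 14 5,7-difluoro-3-hydroxy-6-methoxy-2-[4-(3-methylbut-2-enyloxy)phenyl]-4H-chromen-4-one
Product: 15 5,7-difluoro-6-methoxy-3-(methoxymethoxy)-2-[4-(3-methylbut-2-enyloxy)phenyl]-4H-chromen-4-one
Conditions: MOMCl, i-Pr2NEt, CH2Cl2, 0 °C to rt
Reagents that add atoms: chloromethyl methyl ether, COCCl
Why: O-alkylation of the acidic 3-hydroxyl as its acetal; this stops a 3-oxyanion from forming under alkoxide and draining the carbonyl activation needed in step 9.

Step 9
Reactants: 15 5,7-difluoro-6-methoxy-3-(methoxymethoxy)-2-[4-(3-methylbut-2-enyloxy)phenyl]-4H-chromen-4-one; 16 2-(trimethylsilyl)ethanol (first equivalent, for the C7 ether)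
Product: 19 6-methoxy-3-(methoxymethoxy)-2-[4-(3-methylbut-2-enyloxy)phenyl]-5,7-bis[2-(trimethylsilyl)ethoxy]-4H-chromen-4-one, via sodium 2-(trimethylsilyl)ethoxide 17 (not isolated), via monoether 18 (not isolated)
Conditions: 16 (2.6 equiv), NaH (2.5 equiv), THF, 0 °C; then 15, THF–DMPU, rt to 60 °C
Reagents that add atoms: 2-(trimethylsilyl)ethanol (second equivalent of 16, for the C5 ether), C[Si](C)(C)CCO
Why: Each substitution is an addition–elimination (SNAr): alkoxide 17 adds to a fluorine-bearing carbon, the charge of the Meisenheimer anion runs through C4a into the C4 carbonyl, and fluoride is expelled. The closest known reaction type is displacement by alkoxides of fluoride ortho or para to an aryl ketone, with 2-(trimethylsilyl)ethoxide as an established hydroxide surrogate. No ring is closed and no stereocentre is formed; two C–O bonds are made, each from one equivalent of 17. C7 (para, flanked only by H-8 and the methoxyl) should react first at room temperature to give 18, and C5 (peri to the carbonyl) on warming, where the carbonyl-bound sodium ion can deliver the alkoxide. Site selectivity is secured because C6 is meta to the carbonyl and its methoxyl, twisted out of plane by two neighbours, acts mainly as an inductive acceptor. Conjugate addition at C2 is disfavoured by the donor 4-alkoxyphenyl and 3-alkoxy groups, and any adduct there can revert. Each product is a neutral ether and not a phenoxide, so the ring keeps enough electrophilicity for the second displacement. Sodium is chosen so that fluoride leaves solution as NaF and cannot attack silicon.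

Step 10
Reactants: 19 6-methoxy-3-(methoxymethoxy)-2-[4-(3-methylbut-2-enyloxy)phenyl]-5,7-bis[2-(trimethylsilyl)ethoxy]-4H-chromen-4-one
Product: 20 5,7-dihydroxy-6-methoxy-3-(methoxymethoxy)-2-[4-(3-methylbut-2-enyloxy)phenyl]-4H-chromen-4-one
Conditions: Bu4NF, THF, rt to 50 °C; aq NH4Cl
Reagents that add atoms: none
Why: Fluoride attacks silicon and each ether fragments by β-elimination to ethene and a phenoxide. The C5 and C7 oxygens are vinylogous carboxylates and good leaving groups, and the acetal, methoxyl and prenyl ether are inert to fluoride.

Step 11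
Reactants: 20 5,7-dihydroxy-6-methoxy-3-(methoxymethoxy)-2-[4-(3-methylbut-2-enyloxy)phenyl]-4H-chromen-4-one
Product: 21 3,5,7-trihydroxy-6-methoxy-2-[4-(3-methylbut-2-enyloxy)phenyl]-4H-chromen-4-one (target)
Conditions: HCl (0.5 M in MeOH–THF), 0 °C to rt
Reagents that add atoms: none
Why: Acid-catalysed transacetalisation of the enol methoxymethyl ether to methanol; the acetal oxygen is far more basic and its oxocarbenium far easier to form than the cation from an aryl prenyl ether on an electron-poor ring, so cold dilute acid should discriminate.

## Compound list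

1 | 3,5-difluoro-4-methoxyphenylboronic acid | COc1c(F)cc(B(O)O)cc1F | starting material
2 | 3,5-difluoro-4-methoxyphenol | COc1c(F)cc(O)cc1F | intermediate
3 | 1,3-difluoro-2-methoxy-5-(methoxymethoxy)benzene | COCOc1cc(F)c(OC)c(F)c1 | intermediate
4 | N-methoxy-N-methylacetamide | CC(=O)N(C)OC | starting material
5 | [2,4-difluoro-3-methoxy-6-(methoxymethoxy)phenyl]lithium | [Li]c1c(F)c(OC)c(F)cc1OCOC | intermediate (not isolated)
6 | lithium 1-[2,4-difluoro-3-methoxy-6-(methoxymethoxy)phenyl]-1-[methoxy(methyl)amino]ethanolate (racemic) | CC([O-])(N(C)OC)c1c(F)c(OC)c(F)cc1OCOC.[Li+] | intermediate (not isolated)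
7 | 1-[2,4-difluoro-3-methoxy-6-(methoxymethoxy)phenyl]ethan-1-one | CC(=O)c1c(F)c(OC)c(F)cc1OCOC | intermediate
8 | 1-(2,4-difluoro-6-hydroxy-3-methoxyphenyl)ethan-1-one | CC(=O)c1c(F)c(OC)c(F)cc1O | intermediate
9 | 4-hydroxybenzaldehyde | O=Cc1ccc(O)cc1 | starting material
10 | prenyl bromide (1-bromo-3-methylbut-2-ene) | CC(C)=CCBr | starting material
11 | 4-(3-methylbut-2-enyloxy)benzaldehyde | CC(C)=CCOc1ccc(C=O)cc1 | intermediate
12 | (E)-1-(2,4-difluoro-6-hydroxy-3-methoxyphenyl)-3-[4-(3-methylbut-2-enyloxy)phenyl]prop-2-en-1-one | CC(C)=CCOc1ccc(/C=C/C(=O)c2c(F)c(OC)c(F)cc2O)cc1 | intermediate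
13 | (2R*,3R*)-5,7-difluoro-3-hydroxy-6-methoxy-2-[4-(3-methylbut-2-enyloxy)phenyl]chroman-4-one (trans, racemic, one enantiomer drawn) | CC(C)=CCOc1ccc(cc1)[C@@H]2[C@H](C(=O)c3c(F)c(OC)c(F)cc3O2)O | intermediate (not isolated)
14 | 5,7-difluoro-3-hydroxy-6-methoxy-2-[4-(3-methylbut-2-enyloxy)phenyl]-4H-chromen-4-one | COc1c(F)cc2oc(-c3ccc(OCC=C(C)C)cc3)c(O)c(=O)c2c1F | intermediate
15 | 5,7-difluoro-6-methoxy-3-(methoxymethoxy)-2-[4-(3-methylbut-2-enyloxy)phenyl]-4H-chromen-4-one | COCOc1c(-c2ccc(OCC=C(C)C)cc2)oc2cc(F)c(OC)c(F)c2c1=O | intermediate
16 | 2-(trimethylsilyl)ethanol | C[Si](C)(C)CCO | starting material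
17 | sodium 2-(trimethylsilyl)ethoxide | C[Si](C)(C)CC[O-].[Na+] | intermediate (not isolated)
18 | 5-fluoro-6-methoxy-3-(methoxymethoxy)-2-[4-(3-methylbut-2-enyloxy)phenyl]-7-[2-(trimethylsilyl)ethoxy]-4H-chromen-4-one | COCOc1c(-c2ccc(OCC=C(C)C)cc2)oc2cc(OCC[Si](C)(C)C)c(OC)c(F)c2c1=O | intermediate (not isolated)
19 | 6-methoxy-3-(methoxymethoxy)-2-[4-(3-methylbut-2-enyloxy)phenyl]-5,7-bis[2-(trimethylsilyl)ethoxy]-4H-chromen-4-one | COCOc1c(-c2ccc(OCC=C(C)C)cc2)oc2cc(OCC[Si](C)(C)C)c(OC)c(OCC[Si](C)(C)C)c2c1=O | intermediate
20 | 5,7-dihydroxy-6-methoxy-3-(methoxymethoxy)-2-[4-(3-methylbut-2-enyloxy)phenyl]-4H-chromen-4-one | COCOc1c(-c2ccc(OCC=C(C)C)cc2)oc2cc(O)c(OC)c(O)c2c1=O | intermediate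
21 | 3,5,7-trihydroxy-6-methoxy-2-[4-(3-methylbut-2-enyloxy)phenyl]-4H-chromen-4-one | COc1c(O)cc2oc(-c3ccc(OCC=C(C)C)cc3)c(O)c(=O)c2c1O | target

## Step count and least certain steps

Total step count: 11. Longest linear sequence: 10 (steps 1–4 and 6–11; step 5 is the side branch).

**Step 9 (key step).**
- Risk: the second displacement may stall, because the first ether donates into the carbonyl and C5 is hindered. On heating, the β-silyl alkoxide may collapse in a Peterson-type elimination to a silanolate, or a silylethyl group may be lost early; either would give a phenoxide that shuts down further substitution. Reversible addition at C2 may also slow the reaction.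
- Fallback: the first displacement is run with one equivalent at room temperature and 18 is isolated. Its C5 fluoride is then displaced with the sodium alkoxide of 2-(methylsulfonyl)ethanol (NaH, DMF, 0 °C to rt), a small self-cleaving hydroxide surrogate. This gives 6-methoxy-3-(methoxymethoxy)-2-[4-(3-methylbut-2-enyloxy)phenyl]-5-[2-(methylsulfonyl)ethoxy]-7-[2-(trimethylsilyl)ethoxy]-4H-chromen-4-one F1, which loses methyl vinyl sulfone by E1cB elimination in the same flask to give 5-hydroxy-6-methoxy-3-(methoxymethoxy)-2-[4-(3-methylbut-2-enyloxy)phenyl]-7-[2-(trimethylsilyl)ethoxy]-4H-chromen-4-one F2. Because this is the last substitution, forming the chelated phenoxide is harmless and drives the reaction. Bu4NF then removes the single silylethyl group and the route is rejoined at 20.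

**Step 7.**
- Risk: the oxidative cyclisation may divert to five-membered closure at Cα (aurone pathway), and hydroperoxide may substitute an activated fluoride once ring A is no longer a phenoxide.
- Fallback: from 7, condensation with 11 (KOH, EtOH) gives (E)-1-[2,4-difluoro-3-methoxy-6-(methoxymethoxy)phenyl]-3-[4-(3-methylbut-2-enyloxy)phenyl]prop-2-en-1-one F3. Nucleophilic epoxidation (H2O2, NaOH, MeOH) gives the trans-epoxide [2,4-difluoro-3-methoxy-6-(methoxymethoxy)phenyl]{(2R*,3S*)-3-[4-(3-methylbut-2-enyloxy)phenyl]oxiran-2-yl}methanone F4. HCl in MeOH removes the acetal, and the freed phenol opens the epoxide at the benzylic carbon to give 13, now isolated. Dehydrogenation of 13 with alkaline H2O2 at 0 °C rejoins the route at 14.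

**Step 11.**
- Risk: acid-induced ionisation of the aryl prenyl ether, or addition of HCl or methanol across the trisubstituted alkene, may compete with acetal cleavage.
- Fallback: from 14, the 3-hydroxyl is protected with SEMCl and i-Pr2NEt as 5,7-difluoro-6-methoxy-2-[4-(3-methylbut-2-enyloxy)phenyl]-3-{[2-(trimethylsilyl)ethoxy]methoxy}-4H-chromen-4-one F5. The double substitution of step 9, again with two equivalents of 17, gives 6-methoxy-2-[4-(3-methylbut-2-enyloxy)phenyl]-5,7-bis[2-(trimethylsilyl)ethoxy]-3-{[2-(trimethylsilyl)ethoxy]methoxy}-4H-chromen-4-one F6. Bu4NF in DMPU at 80 °C then removes all three silicon-based groups without acid and gives 21 directly.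

**Step 3.**
- Risk: the ortho-fluoro aryllithium may lose LiF to a benzyne if the temperature rises, or may be quenched by proton transfer from the acetamide instead of adding to it.
- Fallback: from 2, acetylation (Ac2O, pyridine) gives 3,5-difluoro-4-methoxyphenyl acetate F7, and a Fries rearrangement (TfOH, neat, rt to 60 °C) moves the acetyl group to the ortho carbon and rejoins the route at 8. This is kept as a fallback only, because strong acid puts the methoxyl at some risk.

## Further compounds

F1 | step 9 | 6-methoxy-3-(methoxymethoxy)-2-[4-(3-methylbut-2-enyloxy)phenyl]-5-[2-(methylsulfonyl)ethoxy]-7-[2-(trimethylsilyl)ethoxy]-4H-chromen-4-one | COCOc1c(-c2ccc(OCC=C(C)C)cc2)oc2cc(OCC[Si](C)(C)C)c(OC)c(OCCS(C)(=O)=O)c2c1=O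
F2 | step 9 | 5-hydroxy-6-methoxy-3-(methoxymethoxy)-2-[4-(3-methylbut-2-enyloxy)phenyl]-7-[2-(trimethylsilyl)ethoxy]-4H-chromen-4-one | COCOc1c(-c2ccc(OCC=C(C)C)cc2)oc2cc(OCC[Si](C)(C)C)c(OC)c(O)c2c1=O
F3 | step 7 | (E)-1-[2,4-difluoro-3-methoxy-6-(methoxymethoxy)phenyl]-3-[4-(3-methylbut-2-enyloxy)phenyl]prop-2-en-1-one | CC(C)=CCOc1ccc(/C=C/C(=O)c2c(F)c(OC)c(F)cc2OCOC)cc1
F4 | step 7 | [2,4-difluoro-3-methoxy-6-(methoxymethoxy)phenyl]{(2R*,3S*)-3-[4-(3-methylbut-2-enyloxy)phenyl]oxiran-2-yl}methanone (trans, racemic, one enantiomer drawn) | O=C([C@H]1O[C@@H]1c1ccc(OCC=C(C)C)cc1)c1c(F)c(OC)c(F)cc1OCOC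
F5 | step 11 | 5,7-difluoro-6-methoxy-2-[4-(3-methylbut-2-enyloxy)phenyl]-3-{[2-(trimethylsilyl)ethoxy]methoxy}-4H-chromen-4-one | C[Si](C)(C)CCOCOc1c(-c2ccc(OCC=C(C)C)cc2)oc2cc(F)c(OC)c(F)c2c1=O
F6 | step 11 | 6-methoxy-2-[4-(3-methylbut-2-enyloxy)phenyl]-5,7-bis[2-(trimethylsilyl)ethoxy]-3-{[2-(trimethylsilyl)ethoxy]methoxy}-4H-chromen-4-one | C[Si](C)(C)CCOCOc1c(-c2ccc(OCC=C(C)C)cc2)oc2cc(OCC[Si](C)(C)C)c(OC)c(OCC[Si](C)(C)C)c2c1=O
F7 | step 3 | 3,5-difluoro-4-methoxyphenyl acetate | CC(=O)Oc1cc(F)c(OC)c(F)c1
A1 | alternative 1 | trans-3-hydroxy-6-methoxy-5,7-bis(methoxymethoxy)-2-[4-(3-methylbut-2-enyloxy)phenyl]chroman-4-one (racemic, one enantiomer drawn) | CC(C)=CCOc1ccc(cc1)[C@@H]2[C@H](C(=O)c3c(OCOC)c(OC)c(OCOC)cc3O2)O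
A2 | alternative 1 | 3-methoxy-2,4-bis(methoxymethoxy)-6-{1-[4-(3-methylbut-2-enyloxy)phenyl]-2-oxoethoxy}benzaldehyde (racemic) | O=Cc1c(OCOC)c(OC)c(OCOC)cc1OC(C=O)c1ccc(OCC=C(C)C)cc1
A3 | alternative 2 | 2-(4-hydroxyphenyl)-6-methoxy-3,5,7-tris(methoxymethoxy)-4H-chromen-4-one | COCOc1c(-c2ccc(O)cc2)oc2cc(OCOC)c(OC)c(OCOC)c2c1=O
A4 | alternative 2 | 2-ethynyl-6-methoxy-3,5,7-tris(methoxymethoxy)-4H-chromen-4-one | COCOc1c(C#C)oc2cc(OCOC)c(OC)c(OCOC)c2c1=O
A5 | alternative 2 | trans-1-methoxy-3-(trimethylsilyloxy)buta-1,3-diene | CO/C=C/C(=C)O[Si](C)(C)C
A6 | alternative 3 | 5,7-dihydroxy-6-methoxy-3-(methoxymethoxy)-2-[4-(3-methylbut-2-enyloxy)phenyl]-4H-chromen-4-one | COCOc1c(-c2ccc(OCC=C(C)C)cc2)oc2cc(O)c(OC)c(O)c2c1=O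
A7 | alternative 3 | tert-butyl 2-methoxy-4-{5-(methoxymethoxy)-6-[4-(3-methylbut-2-enyloxy)phenyl]-4-oxo-4H-pyran-2-yl}-3-oxobutanoate (racemic) | CC(C)(C)OC(=O)C(OC)C(=O)Cc1cc(=O)c(OCOC)c(-c2ccc(OCC=C(C)C)cc2)o1
A8 | alternative 3 | kojic acid (5-hydroxy-2-(hydroxymethyl)-4H-pyran-4-one) | OCc1cc(=O)c(O)co1
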